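# Proposed synthesis of 7-hydroxy-2-(4-hydroxyphenyl)-3,5,6,8-tetramethoxy-4H-chromen-4-one (19, CNP0539397.0)

## Analysis of the target

The target 19 is a flavone: a 4H-chromen-4-one (benzo ring A fused to pyranone ring C) with a 4-hydroxyphenyl ring B at C2. It has no stereocentre, so the problem is entirely one of regiochemistry. Ring A is fully substituted: C5, C6 and C8 carry methoxy groups and C7 a free hydroxyl, so four contiguous carbons bear oxygen and no C–H bond is left for late functionalisation. C3 carries a further methoxy group and C4' the second phenol. The 7-hydroxyl sits between two methoxy groups and must be told apart from the similar oxygens at C6 and C8. The 5-methoxy group is peri to the C4 carbonyl, which makes it the ether that chelating Lewis acids remove first, and any intermediate with free hydroxyls at both C5 and C8 is an air-sensitive hydroquinone. The difficulty is to build the pentaoxygenated ring A without a long series of aromatic substitutions and to finish with exactly one of its oxygens unmethylated. The strategy rests on C5–C6–C7–C8 being a four-carbon unit with oxygen on every carbon and C5 para to C8, which is the pattern of a dialkyl squarate after ring expansion to a hydroquinone; C4a and C8a are then C3 and C2 of a 2-aryl-3-methoxy-4-pyranone that already holds ring C, ring B and the C3 methoxy group.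

## Retrosynthetic reasoning

**19 from 18.** The two benzylic O–C bonds at O7 and O4' are cut last. Hydrogenolysis is neutral, so the four methyl ethers of 18, including the labile peri one at O5, are not put at risk, and both phenols appear in one step.

**18 from 17 and 17 from 16.** The O–CH3 bonds at O5 and O6 are cut next, and before them the O–benzyl bonds at O7 and O4'. In the tetraphenol 16 the 7- and 4'-hydroxyls are vinylogous acids of the C4 carbonyl, the 6-hydroxyl is an ordinary phenol and the 5-hydroxyl is held in a hydrogen bond to the carbonyl. A mild base and two equivalents of a benzylating agent should therefore mark O7 and O4' and leave O5 and O6 for methylation. This is the point at which O7 is distinguished from O6.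

**16 from 15 and 15 from 14.** The two O–isopropyl bonds and the O4'–benzyl bond are cut with a boron Lewis acid, and before that the O8–CH3 bond. Only O8 of the hydroquinone 14 is methylated at this stage. A plan that methylated O5 as well was dropped, because conditions that cleave isopropyl ethers would also threaten a chelation-activated peri methyl ether. With O5 left free there is no such ether, and O5 is methylated later together with O6. Methylating O8 also removes the oxidation-prone hydroquinone.

**14 from 11 (key disconnection).** The C8–C8a bond is cut and ring A is folded back into a four-membered ring. In the forward direction the cyclobutenone 11 must open to a dienylketene and reclose on the hydrogen-bearing pyranone carbon. This makes ring A and places all four of its oxygens in one step.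

**11 from 8 and 9.** The bond between the carbinol carbon (future C5) and the pyranone carbon (future C4a) is cut. It is formed by adding the pyranonyl Grignard reagent 10, made from iodide 8, to one carbonyl of the symmetric squarate 9. The symmetry of 9 means only one adduct can form.

**8 from 7 and 7 from 6.** The C–I bond is cut back to the C–H of pyranone 7, and the O–CH3 bond at the future C3 back to the enolic hydroxyl of 6. The methoxy group is installed early because the hydroxyl is acidic and would interfere with the organometallic step.

**6 from 5 and 5 from 4.** The aromatic pyranone is traced to the furan carbinol 4 through the ring-expanded hemiacetal 5. The carbonyl carbon of 6 is the brominated furan carbon of 4, so the bromine acts as the leaving group that is replaced by oxygen. A furan without this bromine would need halogenation after ring expansion, in the presence of the electron-rich benzyloxyphenyl ring, and was not chosen for that reason.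

**4 from 1 and 2.** The aryl–carbinol C–C bond is cut to the aryl bromide 1 (as Grignard reagent 3) and the aldehyde 2. This joins ring B to the future ring C in the first step.

## Alternatives that were turned down

**Alternative 1:** The disconnection cuts both bonds from ring A to ring C (O1–C8a and C4–C4a) and also O1–C2. In the forward key step a fluoride-released aryne A2 (3,4-dimethoxy-5-(methoxymethoxy)benzyne) would insert into the acyl C–O bond of the acid A3 ((Z)-3-[4-(benzyloxy)phenyl]-2-methoxyprop-2-enoic acid). The carboxylate oxygen adds to the aryne carbon remote from the flanking methoxy group, the aryl anion attacks the acyl carbon, and the resulting ortho-acylphenoxide closes by oxa-Michael addition to the chromanone A1.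
- For it: three bonds form in one flask, the 3-alkoxy group of the aryne sets the regiochemistry, and O7 is differentiated from the start as a methoxymethyl ether. On this last point it is stronger than the chosen route, which must differentiate O7 from O6 by acidity.
- Against it: A1 carries hydrogen at C8, so the fourth ring-A oxygen must be introduced afterwards on a crowded, electron-rich ring (halogenation, C–O bond formation, methylation). The chromanone must also be dehydrogenated to the chromone. The aryne A2 needs a pentasubstituted precursor with three differentiated oxygens that is itself a multi-step target.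
- Comparison: the chosen route takes all four ring-A oxygens, including the one at C8, from one purchased C4 unit and leaves no C–H oxidation on ring A.

**Alternative 2:** The disconnection is the C3–C4 bond. An N-heterocyclic carbene from a triazolium salt would turn the aryl aldehyde of the dialdehyde A5 (4-(benzyloxy)-2-{1-[4-(benzyloxy)phenyl]-2-oxoethoxy}-3,5,6-trimethoxybenzaldehyde) into an acyl-anion equivalent, which adds to the aliphatic aldehyde to close ring C as the 3-hydroxychroman-4-one A4.
- For it: the conditions are mild and catalytic, the C4 ketone and C3 oxygen arrive together, and both benzyl ethers are already in place. Only dehydrogenation, 3-O-methylation and hydrogenolysis would follow, so the endgame is shorter than the five steps of the chosen route.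
- Against it: the aryl aldehyde is flanked by two ortho substituents on an electron-rich ring and is slow to form the acyl-anion equivalent. The other aldehyde is an enolisable α-aryl-α-aryloxy acetaldehyde, prone to β-elimination of the phenoxide and to self-condensation. If the roles of the two aldehydes reverse, the regioisomeric acyloin results. Making A5 means O-alkylating a fully substituted salicylaldehyde whose oxygen pattern, with O7 already differentiated, has to be built by classical aromatic chemistry.
- Comparison: the central difficulty of the target is moved into the starting material rather than solved, whereas the chosen route solves it in the key step.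

**Alternative 3:** The disconnection removes C3 as a one-carbon unit (C2–C3 and C3–C4). Dibromocarbene A8, made from a haloform and an alkoxide base, would add to the enol-ether double bond of the benzofuran A7 ({[6-(benzyloxy)-2-[4-(benzyloxy)phenyl]-4,5,7-trimethoxy-1-benzofuran-3-yl]oxy}(tert-butyl)dimethylsilane; the silyl group is assumed to be tert-butyldimethylsilyl). The dibromocyclopropane would open with loss of bromide and of the silyl group to the 3-bromochromone A6, a Ciamician–Dennstedt-type ring expansion.
- For it: the chromone oxidation level is reached directly, ring expansion of silyl enol ethers by dihalocarbenes is established, and both benzyl ethers are in place. On paper only bromide-to-methoxide exchange and hydrogenolysis remain, which is shorter than the chosen endgame.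
- Against it: the double bond of A7 is tetrasubstituted, part of an aromatic furan, and shielded by the aryl group and the peri methoxy group. The silyl enol ether and its parent 2-arylbenzofuranone are labile to strong base and to air. The exchange at C3 of A6 is not a simple substitution, since alkoxides attack C2 of 3-haloflavones and trigger ring opening or contraction; a metal-catalysed C–O coupling on a hindered vinylic bromide would be needed. Ring A again comes from a long classical sequence.
- Comparison: the chosen route carries the C3 methoxy group from the pyranone stage and builds ring A in the key step.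

Key step: step 7

Remark on the chemistry: compounds 4, 5, 11 and 13 contain stereocentres that are destroyed later in the route. They are used as racemates (5 as a mixture of diastereomers), and no stereocontrol is needed anywhere.

## Route

Step 1
Reactants: 1 1-(benzyloxy)-4-bromobenzene; 2 3-bromofuran-2-carbaldehyde
Product: 4 [4-(benzyloxy)phenyl](3-bromofuran-2-yl)methanol (racemic), via [4-(benzyloxy)phenyl]magnesium bromide 3 (not isolated)
Conditions: Mg, THF, 50 °C; then 2, THF, −78 → 0 °C; sat. aq. NH4Cl
Reagents that add atoms: none
Why: Grignard formation from the aryl bromide and 1,2-addition to the aldehyde; at −78 °C addition to the formyl group is far faster than bromine–magnesium exchange at the furan, and the new carbinol centre forms without control (racemic), which is immaterial because it becomes sp2 in step 3.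

Step 2
Reactants: 4 [4-(benzyloxy)phenyl](3-bromofuran-2-yl)methanol
Product: 5 2-[4-(benzyloxy)phenyl]-4-bromo-6-hydroxy-2H-pyran-3(6H)-one (racemic mixture of C2/C6 diastereomers)
Conditions: NBS, NaHCO3, THF/H2O (4:1), 0 °C
Reagents that add atoms: water, O
Why: Achmatowicz rearrangement: the electrophilic bromine attacks the unsubstituted furan C5, water adds, the ring opens to a cis-enedione and the carbinol oxygen recloses on the aldehyde, so the furan bromine ends up at C4 of the enone. The furan is far more nucleophilic than the benzyloxyphenyl ring and the bicarbonate buffer protects the ionisable carbinol; both stereocentres are uncontrolled and are lost in step 3.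

Step 3
Reactants: 5 2-[4-(benzyloxy)phenyl]-4-bromo-6-hydroxy-2H-pyran-3(6H)-one
Product: 6 2-[4-(benzyloxy)phenyl]-3-hydroxy-4H-pyran-4-one
Conditions: 1 M aq. H2SO4/1,4-dioxane (1:1), 90 °C
Reagents that add atoms: water, O
Why: Acid-mediated hydrolytic aromatisation of a 4-halo-6-hydroxy-2H-pyran-3(6H)-one, a known route to 2-substituted 3-hydroxy-4-pyranones: loss of the anomeric hydroxyl and enolisation through the benzylic C2–H give a 4-bromo-3-hydroxypyrylium ion, water adds at C4 and hydrogen bromide is expelled. Because the leaving group was brought in with 2, no free halogen meets the electron-rich aryl ether, and an aryl benzyl ether tolerates dilute aqueous acid.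

Step 4
Reactants: 6 2-[4-(benzyloxy)phenyl]-3-hydroxy-4H-pyran-4-one
Product: 7 2-[4-(benzyloxy)phenyl]-3-methoxy-4H-pyran-4-one
Conditions: MeI, K2CO3, DMF, rt
Reagents that add atoms: iodomethane, CI
Why: Williamson O-alkylation of the acidic enolic hydroxyl of a 3-hydroxy-4-pyranone; it fixes the future C3 methoxy group and removes the acidic proton before the organometallic step.

Step 5
Reactants: 7 2-[4-(benzyloxy)phenyl]-3-methoxy-4H-pyran-4-one
Product: 8 2-[4-(benzyloxy)phenyl]-5-iodo-3-methoxy-4H-pyran-4-one
Conditions: I2, pyridine, CHCl3, rt → 50 °C, dark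
Reagents that add atoms: iodine, II
Why: α-Iodination of a cyclic β-oxygenated enone by the iodine–pyridine method (conjugate addition of pyridine at C6, iodination of the enolate at C5, loss of pyridinium); C5 is the only position this addition–elimination sequence can reach, and because no strongly electrophilic iodine species is generated the aryl ether ring should be left alone.

Step 6
Reactants: 8 2-[4-(benzyloxy)phenyl]-5-iodo-3-methoxy-4H-pyran-4-one; 9 diisopropyl squarate (3,4-diisopropoxycyclobut-3-ene-1,2-dione)
Product: 11 4-{6-[4-(benzyloxy)phenyl]-5-methoxy-4-oxo-4H-pyran-3-yl}-4-hydroxy-2,3-diisopropoxycyclobut-2-en-1-one (racemic), via {6-[4-(benzyloxy)phenyl]-5-methoxy-4-oxo-4H-pyran-3-yl}magnesium chloride 10 (not isolated)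
Conditions: iPrMgCl·LiCl, THF, −40 °C; cannulated into 9, THF, −78 °C; sat. aq. NH4Cl at −78 °C
Reagents that add atoms: none
Why: Iodine–magnesium exchange on an α-iodo vinylogous ester followed by 1,2-addition to one squarate carbonyl; α-magnesiated β-alkoxy enones (magnesiated 1,3-dioxin-4-ones and uracils) are known to survive at low temperature, and the magnesium alkoxide of the adduct blocks a second addition. Because 9 is symmetric only one constitution can form; the carbinol centre is racemic and is lost in step 7, and the work-up is kept neutral because acid converts such adducts into cyclobutenediones.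

Step 7
Reactants: 11 4-{6-[4-(benzyloxy)phenyl]-5-methoxy-4-oxo-4H-pyran-3-yl}-4-hydroxy-2,3-diisopropoxycyclobut-2-en-1-one
Product: 14 2-[4-(benzyloxy)phenyl]-5,8-dihydroxy-6,7-diisopropoxy-3-methoxy-4H-chromen-4-one, via (Z)-dienylketene 12 (not isolated), via 8aH-chromene-4,8-dione tautomer 13 (not isolated)
Conditions: degassed p-xylene (0.01 M), 138 °C, Ar; aq. Na2S2O4 wash
Reagents that add atoms: none
Why: Heating opens the cyclobutenone by conrotatory 4π-electrocyclic cleavage of the C1–C4 bond, and the torquoselectivity of this opening turns the electron-donating hydroxyl outward, so the pyranonyl group ends up cis to the ketene in the (Z)-dienylketene 12. Ring A is then closed by a thermal disrotatory 6π-electrocyclisation in which the ketene carbon (future C8) bonds to the hydrogen-bearing C2 of the pyranone (future C8a), giving the dienone 13. Enolisation of 13 with loss of the C8a hydrogen is driven by aromatisation and delivers the hydroquinone 14; no stereocentre survives, since the carbinol centre of 11 becomes sp2 in 12 and the C8a centre of 13 is erased by the tautomerisation. The closest known reaction type is the Moore rearrangement of 4-alkenyl-, 4-aryl- and 4-heteroaryl-4-hydroxycyclobutenones made from squarates, of which the 4-oxo-4H-pyran-3-yl group is a further member offering the same C=C–H unit. The step needs torquoselectivity and site selectivity: the first is secured by the hydroxyl donor, the second by C2 of the pyranone being the only sp2 carbon that can reach the ketene carbon through a six-membered transition state, whereas the pyranone carbonyl oxygen would need a seven-membered one. Regiochemistry within ring A is not an issue because 9 is symmetric, so both enol-ether oxygens end up at C6 and C7 and the two former carbonyl carbons at C5 and C8. High dilution and exclusion of air suppress intermolecular ketene trapping and oxidation of 14.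

Step 8
Reactants: 14 2-[4-(benzyloxy)phenyl]-5,8-dihydroxy-6,7-diisopropoxy-3-methoxy-4H-chromen-4-one
Product: 15 2-[4-(benzyloxy)phenyl]-5-hydroxy-6,7-diisopropoxy-3,8-dimethoxy-4H-chromen-4-one
Conditions: MeI (1.1 equiv), K2CO3 (1.2 equiv), degassed acetone, rt, Ar
Reagents that add atoms: iodomethane, CI
Why: Selective Williamson methylation: the 5-hydroxyl is locked in a hydrogen bond to the C4 carbonyl and is much less nucleophilic under mild carbonate conditions, so one equivalent of iodomethane should methylate O8 only; this also removes the air-sensitive hydroquinone.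

Step 9
Reactants: 15 2-[4-(benzyloxy)phenyl]-5-hydroxy-6,7-diisopropoxy-3,8-dimethoxy-4H-chromen-4-one
Product: 16 5,6,7-trihydroxy-2-(4-hydroxyphenyl)-3,8-dimethoxy-4H-chromen-4-one
Conditions: BCl3 (6 equiv), pentamethylbenzene, CH2Cl2, −78 → 0 °C; MeOH, then H2O
Reagents that add atoms: none
Why: Lewis-acid dealkylation: BCl3 cleaves secondary alkyl (isopropyl) and benzyl aryl ethers by ionisation at low temperature, whereas unassisted aryl methyl ethers need chloride attack on a methyl group and are slow. The only chelation-activated ether position, O5, is deliberately left as a free hydroxyl, so there is no peri methyl ether to lose, and pentamethylbenzene traps the benzyl cation.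

Step 10
Reactants: 16 5,6,7-trihydroxy-2-(4-hydroxyphenyl)-3,8-dimethoxy-4H-chromen-4-one
Product: 17 7-(benzyloxy)-2-[4-(benzyloxy)phenyl]-5,6-dihydroxy-3,8-dimethoxy-4H-chromen-4-one
Conditions: BnBr (2.1 equiv), K2CO3 (2.2 equiv), DMF, 0 °C → rt, Ar
Reagents that add atoms: benzyl bromide, BrCc1ccccc1
Why: Acidity-controlled Williamson etherification: the 7- and 4'-hydroxyls are vinylogous acids of the C4 carbonyl and are deprotonated first, the 6-hydroxyl is an ordinary phenol and the 5-hydroxyl is chelated, as in the known selective 7-O-alkylation of 5,6,7-trihydroxyflavones; two equivalents of benzyl bromide should therefore give the 7,4'-dibenzyl ether.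

Step 11
Reactants: 17 7-(benzyloxy)-2-[4-(benzyloxy)phenyl]-5,6-dihydroxy-3,8-dimethoxy-4H-chromen-4-one
Product: 18 7-(benzyloxy)-2-[4-(benzyloxy)phenyl]-3,5,6,8-tetramethoxy-4H-chromen-4-one
Conditions: Me2SO4 (excess), K2CO3, acetone, reflux
Reagents that add atoms: dimethyl sulfate, COS(=O)(=O)OC
Why: Exhaustive Williamson methylation under forcing conditions, the standard way to methylate a chelated 5-hydroxyl of a flavone together with the neighbouring 6-hydroxyl; benzyl and methyl ethers are inert.

Step 12
Reactants: 18 7-(benzyloxy)-2-[4-(benzyloxy)phenyl]-3,5,6,8-tetramethoxy-4H-chromen-4-one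
Product: 19 7-hydroxy-2-(4-hydroxyphenyl)-3,5,6,8-tetramethoxy-4H-chromen-4-one
Conditions: H2 (1 atm), Pd/C (10%), EtOAc/MeOH, rt
Reagents that add atoms: none
Why: Hydrogenolysis of the two aryl benzyl ethers over palladium on carbon; the tetrasubstituted C2=C3 bond of the chromone and the methyl ethers are untouched at one atmosphere and room temperature, so both phenols are released in a neutral final step.

## Compound list

1 | 1-(benzyloxy)-4-bromobenzene | Brc1ccc(OCc2ccccc2)cc1 | starting material
2 | 3-bromofuran-2-carbaldehyde | O=Cc1occc1Br | starting material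
3 | [4-(benzyloxy)phenyl]magnesium bromide | Br[Mg]c1ccc(OCc2ccccc2)cc1 | intermediate (not isolated)
4 | [4-(benzyloxy)phenyl](3-bromofuran-2-yl)methanol (racemic) | OC(c1ccc(OCc2ccccc2)cc1)c1occc1Br | intermediate
5 | 2-[4-(benzyloxy)phenyl]-4-bromo-6-hydroxy-2H-pyran-3(6H)-one (racemic mixture of diastereomers) | OC1OC(c2ccc(OCc3ccccc3)cc2)C(=O)C(Br)=C1 | intermediate
6 | 2-[4-(benzyloxy)phenyl]-3-hydroxy-4H-pyran-4-one | O=c1ccoc(-c2ccc(OCc3ccccc3)cc2)c1O | intermediate
7 | 2-[4-(benzyloxy)phenyl]-3-methoxy-4H-pyran-4-one | COc1c(-c2ccc(OCc3ccccc3)cc2)occc1=O | intermediate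
8 | 2-[4-(benzyloxy)phenyl]-5-iodo-3-methoxy-4H-pyran-4-one | COc1c(-c2ccc(OCc3ccccc3)cc2)occ(I)c1=O | intermediate
9 | diisopropyl squarate (3,4-diisopropoxycyclobut-3-ene-1,2-dione) | CC(C)OC1=C(OC(C)C)C(=O)C1=O | starting material
10 | {6-[4-(benzyloxy)phenyl]-5-methoxy-4-oxo-4H-pyran-3-yl}magnesium chloride (LiCl complex) | COc1c(-c2ccc(OCc3ccccc3)cc2)occ([Mg]Cl)c1=O | intermediate (not isolated)
11 | 4-{6-[4-(benzyloxy)phenyl]-5-methoxy-4-oxo-4H-pyran-3-yl}-4-hydroxy-2,3-diisopropoxycyclobut-2-en-1-one (racemic) | CC(C)OC1=C(OC(C)C)C(O)(c2coc(-c3ccc(OCc4ccccc4)cc3)c(OC)c2=O)C1=O | intermediate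
12 | (3Z)-4-{6-[4-(benzyloxy)phenyl]-5-methoxy-4-oxo-4H-pyran-3-yl}-4-hydroxy-2,3-diisopropoxybuta-1,3-dien-1-one | O=C=C(OC(C)C)/C(OC(C)C)=C(/O)c1coc(-c2ccc(OCc3ccccc3)cc2)c(OC)c1=O | intermediate (not isolated)
13 | 2-[4-(benzyloxy)phenyl]-5-hydroxy-6,7-diisopropoxy-3-methoxy-8aH-chromene-4,8-dione (racemic) | COC1=C(c2ccc(OCc3ccccc3)cc2)OC2C(=O)C(OC(C)C)=C(OC(C)C)C(O)=C2C1=O | intermediate (not isolated)
14 | 2-[4-(benzyloxy)phenyl]-5,8-dihydroxy-6,7-diisopropoxy-3-methoxy-4H-chromen-4-one | COc1c(-c2ccc(OCc3ccccc3)cc2)oc2c(O)c(OC(C)C)c(OC(C)C)c(O)c2c1=O | intermediate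
15 | 2-[4-(benzyloxy)phenyl]-5-hydroxy-6,7-diisopropoxy-3,8-dimethoxy-4H-chromen-4-one | COc1c(-c2ccc(OCc3ccccc3)cc2)oc2c(OC)c(OC(C)C)c(OC(C)C)c(O)c2c1=O | intermediate
16 | 5,6,7-trihydroxy-2-(4-hydroxyphenyl)-3,8-dimethoxy-4H-chromen-4-one | COc1c(-c2ccc(O)cc2)oc2c(OC)c(O)c(O)c(O)c2c1=O | intermediate
17 | 7-(benzyloxy)-2-[4-(benzyloxy)phenyl]-5,6-dihydroxy-3,8-dimethoxy-4H-chromen-4-one | COc1c(-c2ccc(OCc3ccccc3)cc2)oc2c(OC)c(OCc3ccccc3)c(O)c(O)c2c1=O | intermediate
18 | 7-(benzyloxy)-2-[4-(benzyloxy)phenyl]-3,5,6,8-tetramethoxy-4H-chromen-4-one | COc1c(-c2ccc(OCc3ccccc3)cc2)oc2c(OC)c(OCc3ccccc3)c(OC)c(OC)c2c1=O | intermediate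
19 | 7-hydroxy-2-(4-hydroxyphenyl)-3,5,6,8-tetramethoxy-4H-chromen-4-one | COc1c(O)c(OC)c2oc(-c3ccc(O)cc3)c(OC)c(=O)c2c1OC | target

## Step count and least certain steps

Total step count: 12. Longest linear sequence: 12 steps (from 1 or 2 to 19); 9 is purchased.

**Step 7 (key step).**
- Risk: the ketene 12 may be consumed before it closes. Closure onto the pyranone costs the cross-conjugation of the γ-pyrone and may be slower than for a simple alkenyl group, so the free tertiary hydroxyl can add to the ketene (intramolecularly after inward rotation, or intermolecularly). Oxidation of the hydroquinone during isolation is a second, reversible loss.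
- Fallback: set out from 11 and silylate the tertiary alcohol (TMSCl, imidazole, DMF) to 4-{6-[4-(benzyloxy)phenyl]-5-methoxy-4-oxo-4H-pyran-3-yl}-2,3-diisopropoxy-4-[(trimethylsilyl)oxy]cyclobut-2-en-1-one F1. The silyloxy group still rotates outward but can no longer trap the ketene. Thermolysis in p-xylene should give 2-[4-(benzyloxy)phenyl]-8-hydroxy-6,7-diisopropoxy-3-methoxy-5-[(trimethylsilyl)oxy]-4H-chromen-4-one F2, and dilute aqueous acid in THF removes the silyl group, returning to the route at 14.

**Step 6.**
- Risk: the Grignard reagent 10 may decompose before it adds, either by β-elimination of the ring oxygen (opening the pyranone) or by competing addition of the exchange reagent to C6 of the pyranone.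
- Fallback: set out from 8 and insert zinc directly (Zn dust, LiCl, THF, 25–40 °C) to give {6-[4-(benzyloxy)phenyl]-5-methoxy-4-oxo-4H-pyran-3-yl}zinc iodide F3. This covalent, non-basic reagent does not fragment. It is added to 9 in the presence of MgCl2 (Lewis-acid-promoted addition of organozinc halides to ketones), returning at 11.

**Step 3.**
- Risk: cation-driven decomposition. The hemiacetal and the electron-rich benzylic C2 ionise in hot acid, so oligomerisation or loss of the benzyl ether can outrun addition of water at C4.
- Fallback: set out from the Grignard reagent 3 and buy the pyranone ring instead of making it.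
  - Compound 3 is converted with B(OMe)3 and aqueous acid into [4-(benzyloxy)phenyl]boronic acid F4.
  - Commercial 3-hydroxy-4H-pyran-4-one is brominated at its enol-activated C2 (NBS, MeCN) to 2-bromo-3-hydroxy-4H-pyran-4-one F5 and O-methylated (MeI, K2CO3) to 2-bromo-3-methoxy-4H-pyran-4-one F6.
  - Suzuki–Miyaura coupling of F4 with F6 (Pd(PPh3)4, K2CO3, dioxane/H2O, 80 °C) returns to the route at 7.

**Step 9.**
- Risk: over-dealkylation. Once O7 carries boron, chloride can also attack the neighbouring 8-methyl ether, or the 3-methyl ether next to the complexed carbonyl. The pyrogallol-type product can also oxidise during work-up.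
- Fallback: set out from 10 and avoid the Lewis acid by using purchased di-tert-butyl squarate (3,4-di-tert-butoxycyclobut-3-ene-1,2-dione) in place of 9.
  - Addition gives 4-{6-[4-(benzyloxy)phenyl]-5-methoxy-4-oxo-4H-pyran-3-yl}-2,3-di-tert-butoxy-4-hydroxycyclobut-2-en-1-one F7.
  - The same thermal rearrangement gives 2-[4-(benzyloxy)phenyl]-6,7-di-tert-butoxy-5,8-dihydroxy-3-methoxy-4H-chromen-4-one F8.
  - Selective 8-O-methylation gives 2-[4-(benzyloxy)phenyl]-6,7-di-tert-butoxy-5-hydroxy-3,8-dimethoxy-4H-chromen-4-one F9.
  - CF3CO2H in CH2Cl2 at room temperature removes both tert-butyl groups as isobutene without touching methyl or benzyl ethers, giving 2-[4-(benzyloxy)phenyl]-5,6,7-trihydroxy-3,8-dimethoxy-4H-chromen-4-one F10.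
  - Mono-benzylation at O7 (BnBr 1.05 equiv, KHCO3, DMF) returns to the route at 17.

**Step 10.**
- Risk: insufficient site selectivity between O7 and O6, with over-alkylation, because the 8-methoxy group crowds O7.
- Fallback: set out from 16 and select by ester lability instead of alkylation rate.
  - Peracetylation (Ac2O, pyridine, DMAP) gives 4-[5,6,7-tris(acetyloxy)-3,8-dimethoxy-4-oxo-4H-chromen-2-yl]phenyl acetate F11.
  - Thiolysis (PhSH, imidazole, NMP, 0 °C) removes the acetates of the two most acidic phenols, giving 7-hydroxy-2-(4-hydroxyphenyl)-3,8-dimethoxy-4-oxo-4H-chromene-5,6-diyl diacetate F12.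
  - Benzylation (BnBr, K2CO3, acetone) gives 7-(benzyloxy)-2-[4-(benzyloxy)phenyl]-3,8-dimethoxy-4-oxo-4H-chromene-5,6-diyl diacetate F13.
  - Methanolysis of the two remaining acetates (K2CO3, MeOH) returns to the route at 17.

## Further compounds

F1 | step 7 | 4-{6-[4-(benzyloxy)phenyl]-5-methoxy-4-oxo-4H-pyran-3-yl}-2,3-diisopropoxy-4-[(trimethylsilyl)oxy]cyclobut-2-en-1-one (racemic) | CC(C)OC1=C(OC(C)C)C(O[Si](C)(C)C)(c2coc(-c3ccc(OCc4ccccc4)cc3)c(OC)c2=O)C1=O
F2 | step 7 | 2-[4-(benzyloxy)phenyl]-8-hydroxy-6,7-diisopropoxy-3-methoxy-5-[(trimethylsilyl)oxy]-4H-chromen-4-one | COc1c(-c2ccc(OCc3ccccc3)cc2)oc2c(O)c(OC(C)C)c(OC(C)C)c(O[Si](C)(C)C)c2c1=O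
F3 | step 6 | {6-[4-(benzyloxy)phenyl]-5-methoxy-4-oxo-4H-pyran-3-yl}zinc iodide | COc1c(-c2ccc(OCc3ccccc3)cc2)occ([Zn]I)c1=O
F4 | step 3 | [4-(benzyloxy)phenyl]boronic acid | OB(O)c1ccc(OCc2ccccc2)cc1
F5 | step 3 | 2-bromo-3-hydroxy-4H-pyran-4-one | O=c1ccoc(Br)c1O
F6 | step 3 | 2-bromo-3-methoxy-4H-pyran-4-one | COc1c(Br)occc1=O
F7 | step 9 | 4-{6-[4-(benzyloxy)phenyl]-5-methoxy-4-oxo-4H-pyran-3-yl}-2,3-di-tert-butoxy-4-hydroxycyclobut-2-en-1-one (racemic) | CC(C)(C)OC1=C(OC(C)(C)C)C(O)(c2coc(-c3ccc(OCc4ccccc4)cc3)c(OC)c2=O)C1=O
F8 | step 9 | 2-[4-(benzyloxy)phenyl]-6,7-di-tert-butoxy-5,8-dihydroxy-3-methoxy-4H-chromen-4-one | COc1c(-c2ccc(OCc3ccccc3)cc2)oc2c(O)c(OC(C)(C)C)c(OC(C)(C)C)c(O)c2c1=O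
F9 | step 9 | 2-[4-(benzyloxy)phenyl]-6,7-di-tert-butoxy-5-hydroxy-3,8-dimethoxy-4H-chromen-4-one | COc1c(-c2ccc(OCc3ccccc3)cc2)oc2c(OC)c(OC(C)(C)C)c(OC(C)(C)C)c(O)c2c1=O
F10 | step 9 | 2-[4-(benzyloxy)phenyl]-5,6,7-trihydroxy-3,8-dimethoxy-4H-chromen-4-one | COc1c(-c2ccc(OCc3ccccc3)cc2)oc2c(OC)c(O)c(O)c(O)c2c1=O
F11 | step 10 | 4-[5,6,7-tris(acetyloxy)-3,8-dimethoxy-4-oxo-4H-chromen-2-yl]phenyl acetate | COc1c(-c2ccc(OC(C)=O)cc2)oc2c(OC)c(OC(C)=O)c(OC(C)=O)c(OC(C)=O)c2c1=O
F12 | step 10 | 7-hydroxy-2-(4-hydroxyphenyl)-3,8-dimethoxy-4-oxo-4H-chromene-5,6-diyl diacetate | COc1c(-c2ccc(O)cc2)oc2c(OC)c(O)c(OC(C)=O)c(OC(C)=O)c2c1=O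
F13 | step 10 | 7-(benzyloxy)-2-[4-(benzyloxy)phenyl]-3,8-dimethoxy-4-oxo-4H-chromene-5,6-diyl diacetate | COc1c(-c2ccc(OCc3ccccc3)cc2)oc2c(OC)c(OCc3ccccc3)c(OC(C)=O)c(OC(C)=O)c2c1=O
A1 | alternative 1 | 2-[4-(benzyloxy)phenyl]-3,5,6-trimethoxy-7-(methoxymethoxy)chroman-4-one (racemic mixture of C2/C3 diastereomers) | COCOc1cc2OC(c3ccc(OCc4ccccc4)cc3)C(OC)C(=O)c2c(OC)c1OC
A2 | alternative 1 | 3,4-dimethoxy-5-(methoxymethoxy)benzyne | COCOC1=CC#CC(OC)=C1OC
A3 | alternative 1 | (Z)-3-[4-(benzyloxy)phenyl]-2-methoxyprop-2-enoic acid | CO/C(=C\c1ccc(OCc2ccccc2)cc1)C(=O)O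
A4 | alternative 2 | 7-(benzyloxy)-2-[4-(benzyloxy)phenyl]-3-hydroxy-5,6,8-trimethoxychroman-4-one (racemic mixture of diastereomers) | COc1c(OCc2ccccc2)c(OC)c2OC(c3ccc(OCc4ccccc4)cc3)C(O)C(=O)c2c1OC
A5 | alternative 2 | 4-(benzyloxy)-2-{1-[4-(benzyloxy)phenyl]-2-oxoethoxy}-3,5,6-trimethoxybenzaldehyde (racemic) | COc1c(OCc2ccccc2)c(OC)c(OC(C=O)c2ccc(OCc3ccccc3)cc2)c(C=O)c1OC
A6 | alternative 3 | 7-(benzyloxy)-2-[4-(benzyloxy)phenyl]-3-bromo-5,6,8-trimethoxy-4H-chromen-4-one | COc1c(OCc2ccccc2)c(OC)c2oc(-c3ccc(OCc4ccccc4)cc3)c(Br)c(=O)c2c1OC
A7 | alternative 3 | {[6-(benzyloxy)-2-[4-(benzyloxy)phenyl]-4,5,7-trimethoxy-1-benzofuran-3-yl]oxy}(tert-butyl)dimethylsilane | COc1c(OCc2ccccc2)c(OC)c2oc(-c3ccc(OCc4ccccc4)cc3)c(O[Si](C)(C)C(C)(C)C)c2c1OC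
A8 | alternative 3 | dibromocarbene | Br[C]Br
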